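## Structural features

The target is a (3R)-isoflavan. Benzene ring A is fused to dihydropyran ring C (O1, C2, C3, C4, C4a to C8a), and C3 carries aryl ring B, which is fused through C3'/C4' to a 2,2-dimethyl-2H-pyran (called ring D here). Ring A bears the C7 hydroxyl, the C8 prenyl group and the C8a ring oxygen as a contiguous 1,2,3 array. The prenyl group therefore sits between two oxygens, the position that direct prenylation of a resorcinol reaches least cleanly. C3 is the only stereocentre and has no stereogenic neighbour. It is benzylic, flanked by the C2 and C4 methylenes, and cannot epimerise once no carbonyl is attached to it, so it must be set absolutely but only once. The fragile groups are the prenyl alkene, the electron-rich styrene-type double bond and tertiary allylic aryl ether of ring D (acid, electrophiles, hydrogenation, ultraviolet light) and two oxidisable phenols; an o-prenylphenol also closes to a dimethylchroman under acid. The real difficulty is a regiodefined ring A next to a remote stereocentre, reached without acid, hydrogen or strong electrophiles at the end. The key step exploits that C7–O, C8–prenyl and C8a–O are a 2-prenylcyclohexane-1,3-dione at lower oxidation level. C8a is at the same time the acyl carbon of a δ-lactone whose six ring atoms (O1, C2, C3, C4, C4a, C8a) are those of ring C.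

## Logic of the disconnections

27 ⇒ 26. The bond cut is the O–CH2 bond of an allyl ether on the ring B phenol. This oxygen must be masked through Lewis-acid, strong-base and peracid steps. An allyl ether resists the titanium Lewis acid of step 6 and leaves under neutral zerovalent-palladium conditions, whereas an acetal would need acid in the last step on a molecule that holds an o-prenylphenol and ring D. There is no skeletal gain. The forward step must ionise only the allyl ether, which is assured because the prenyl group is bound through carbon.

26 ⇒ 23 ⇒ 22. No skeletal bond is cut. Ring A is taken back from the phenol to a cyclohexenone by removing the C5=C6 unsaturation, with a C6–Se bond as the handle. A non-aromatic ring A can be assembled by carbonyl chemistry with the prenyl position fixed. The forward steps need functionalisation at C6 (α') and not at C4a (γ), and an electrophile and oxidant that spare three alkenes. Elimination can only take a C5 hydrogen, and the C4a hydrogen then tautomerises away.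

22 ⇒ 21. The enol ether bond O1–C8a is cut. Ring C falls away as a condensation of the C2 hydroxyl with one carbonyl of a 1,3-dione. Only C8a is within reach through a six-membered ring, so the two dione oxygens are told apart without a protecting group. The forward step needs an acid too weak to add the dione enol across the prenyl double bond.

21 ⇒ 14 + 19. The bonds C4a–C5 and C8–C8a are cut. This dissolves ring A into a lactone that already holds C3 with its oxygen and C4 chain, and an enone that carries the prenyl group on the carbon that becomes C8. The forward step needs conjugate rather than carbonyl addition, transposition of the first-formed ketone enolate to C8, and acylation on the lactone carbonyl, all without touching C3.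

19 ⇒ 18 ⇒ 15 + 16. The C–C bond between the carbinol carbon and the homoprenyl methylene is cut, and the ketone is taken back to the alcohol. This places the vinyl ketone unambiguously; α-methylenation of a methyl ketone would have to discriminate between CH3 and CH2. The forward steps need 1,2-addition to an enal and a mild oxidation to a polymerisable enone.

14 ⇒ 13 ⇒ 12. The lactone acyl–oxygen bond is cut, and the primary alcohol is traced to an imide carbonyl. The tert-butyl ester is a latent lactone carbonyl that survives hydride. The forward steps need chemoselective reduction of the imide without epimerising the α-aryl centre, and a lactonisation that ring D tolerates.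

12 ⇒ 10 + 11. The bond from the stereocentre to the future C4 is cut. This is the only stereogenic event of the route and is placed where a covalently bound auxiliary controls it and where diastereomers can be separated. The forward step needs a geometrically defined chelated enolate and a Lewis acid that the ring B ether withstands.

10 ⇒ 7 + 8, then 7 ⇒ 5 ⇒ 4. The imide N–acyl bond is cut, then the bond between the benzylic carbon and the carboxyl carbon (one-carbon homologation through an enol ether). The forward steps need a hydrolysis–oxidation pair that spares ring D.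

4 ⇒ 3 ⇒ 1 + 2. The allyl O–C bond is cut, then ring D at the aryl–C4 bond and the O–CMe2 bond. Ring B with ring D then comes in one step from two commercial compounds. The forward step needs ring closure on the oxygen para to the formyl group, which the hydrogen bond of the other hydroxyl ensures.

## Other disconnections considered

Alternative 1: The cut removes ring B through C1'–C2', C2'–C3' and C4'–C5'. It leaves a finished chroman (rings A and C, C3 set, C8 prenyl) carrying the diazo enone arm, (3E)-1-diazo-4-[(3R)-7-(methoxymethoxy)-8-(3-methylbut-2-enyl)chroman-3-yl]but-3-en-2-one A2, and the ynol ether triisopropyl[(5-methylhex-4-en-1-yn-1-yl)oxy]silane A3.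
- Forward step: irradiation of A2 would cause Wolff rearrangement to the vinylketene (3E)-4-[(3R)-7-(methoxymethoxy)-8-(3-methylbut-2-enyl)chroman-3-yl]buta-1,3-dien-1-one A4. A4 would add A3 by [2+2], open by a 4π process, close by a 6π process and tautomerise to 6-[(3R)-7-(methoxymethoxy)-8-(3-methylbut-2-enyl)chroman-3-yl]-2-(3-methylbut-2-enyl)-3-(triisopropylsilyloxy)phenol A1.
- In its favour: three C–C bonds and a benzene ring at its final oxidation level form in one operation without acid or base. In bonds per step and in redox economy this is better than step 11, which needs three more steps to reach the arene. Regiocontrol (ynol ether polarity) is as intrinsic as the ring-size control of the chosen annulation, so the two are equal there.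
- Against it: the key step is spent on the ring that 1 and 2 deliver in one step. Ring D is still missing in A1, and A1 has the 2'-hydroxyl free and the 4'-oxygen silylated, the reverse of what pyran closure needs. A protecting-group exchange and an oxidative cyclisation in the presence of the second prenyl group would follow. The regiodefined ring A and the C3 stereocentre would have to be solved beforehand by other means, and A3 is not commercial.
- Comparison: mechanistically elegant, but structurally misdirected for this target and clearly longer.

Alternative 2: The cut is at C3–C1' and C4–C4a, with boron in the place of C2.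
- Forward step: 6-bromo-5-(methoxymethoxy)-2,2-dimethyl-2H-chromene A7, after bromine–lithium exchange, would be added to vinylboronic acid pinacol ester A8 to give the lithium ate complex A9. Zerovalent palladium (from Pd(OAc)2 and a MandyPhos ligand) would insert into 1-bromo-2,4-bis(tert-butyldimethylsilyloxy)-3-(3-methylbut-2-enyl)benzene A6. With NaOTf taking up bromide, the cationic arylpalladium would bind the vinyl group of A9 and trigger 1,2-migration of ring B from boron to the α-carbon as palladium bonds to the β-carbon. Reductive elimination would give the (R)-boronate A5.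
- In its favour: two C–C bonds and the stereocentre come from three simple pieces in one catalytic enantioselective step. No auxiliary is attached and removed, and both arenes arrive intact. On convergence and on catalytic stereocontrol it is better than the chosen plan, and on step count probably its equal.
- Against it: boron stands where C2 is needed, so a Matteson homologation, oxidation, desilylation, ring C closure and acetal removal follow. Both partners carry ortho oxygen substituents, which should slow the coupling and may erode selectivity, and direct aryl transfer competes. The enantiomeric purity is final, with no diastereomer stage such as 12 for upgrading. A6 requires the regioselective prenylation of a resorcinol, the problem that ring A construction avoids. Arylpalladium intermediates also meet three alkenes.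
- Comparison: the shorter idea, but the less certain execution.

Alternative 3: The cut removes ring A through C8a–C8, C7–C6 and C4a–C8a. It leaves (3E,6R)-7-(tert-butyldimethylsilyloxy)-1-diazo-6-[5-(methoxymethoxy)-2,2-dimethyl-2H-chromen-6-yl]hept-3-en-2-one A11 and A3.
- Forward step: photochemical Wolff rearrangement of A11 would give the vinylketene (3E,6R)-7-(tert-butyldimethylsilyloxy)-6-[5-(methoxymethoxy)-2,2-dimethyl-2H-chromen-6-yl]hepta-1,3-dien-1-one A12. The same [2+2], 4π, 6π cascade with A3 would give 6-{(2R)-3-(tert-butyldimethylsilyloxy)-2-[5-(methoxymethoxy)-2,2-dimethyl-2H-chromen-6-yl]propyl}-2-(3-methylbut-2-enyl)-3-(triisopropylsilyloxy)phenol A10.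
- In its favour: it follows the same strategic idea as the chosen plan (ring A made de novo, prenyl position fixed by the building block, C3 from arylacetyl auxiliary chemistry) but lands directly on the phenol. The C7 and C8a oxygens are already differentiated, and ring C would close by a reliable phenol Mitsunobu etherification. In oxidation-level economy and in bonds per key step (three against two) it is better, and in regiocontrol equal.
- Against it: ring D is photochromic, and ultraviolet light opens 2H-chromenes to o-quinone methides, so the chromophore of A11 competes with the diazo ketone. A11 needs a chiral aldehyde, an enone and a diazo transfer, and an alkene-cleavage route to that aldehyde is barred by ring D. A3 needs its own synthesis, and diazo compounds and photolysis scale poorly. Three deprotection or closure steps follow.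
- Comparison: the overall length is expected to be similar to or above the chosen plan, with the saving at the end paid for at the start.

Key step: step 11

Remarks on the chemistry: isoflavan locants are used throughout. Metal enolates formed by deprotonation are treated as the reacting state of the numbered carbonyl compound and carry no number of their own. The ring B phenol is carried as its allyl ether.

## Steps

Step 1
Reactants: 1 2,4-dihydroxybenzaldehyde; 2 3-methylbut-2-enal
Product: 3 5-hydroxy-2,2-dimethyl-2H-chromene-6-carbaldehyde
Conditions: pyridine, 120 °C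
Reagents that add atoms: none
Why: Base-mediated condensation of the enal at C3 of the resorcinol, loss of water to an o-quinone methide and oxa-6π electrocyclisation build ring D; the C2 hydroxyl is held in a hydrogen bond to the formyl group, so the pyran closes on the C4 oxygen (known chromenylation of 2,4-dihydroxyaryl carbonyl compounds).

Step 2
Reactants: 3 5-hydroxy-2,2-dimethyl-2H-chromene-6-carbaldehyde
Product: 4 5-(allyloxy)-2,2-dimethyl-2H-chromene-6-carbaldehyde
Conditions: allyl bromide, K2CO3, DMF, 50 °C
Reagents that add atoms: allyl bromide, C=CCBr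
Why: Williamson etherification of the hydrogen-bonded phenol; the allyl ether resists the titanium Lewis acid of step 6, strong base and cold peracid, and leaves at the end under neutral conditions.

Step 3
Reactants: 4 5-(allyloxy)-2,2-dimethyl-2H-chromene-6-carbaldehyde
Product: 5 5-(allyloxy)-6-(2-methoxyethenyl)-2,2-dimethyl-2H-chromene (E/Z mixture)
Conditions: Ph3P(CH2OMe)Cl, KOtBu, THF, 0 °C → rt
Reagents that add atoms: (methoxymethyl)triphenylphosphonium chloride, COC[P+](c1ccccc1)(c1ccccc1)c1ccccc1.[Cl-]
Why: Wittig methoxymethylenation of a non-enolisable aryl aldehyde; the alkene geometry is irrelevant because both isomers hydrolyse to the same aldehyde.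

Step 4
Reactants: 5 5-(allyloxy)-6-(2-methoxyethenyl)-2,2-dimethyl-2H-chromene
Product: 7 2-[5-(allyloxy)-2,2-dimethyl-2H-chromen-6-yl]acetic acid, via arylacetaldehyde 6 (not isolated)
Conditions: 2 M HCl, THF, rt; crude 6 then NaClO2, NaH2PO4, 2-methylbut-2-ene, tBuOH–H2O, 0 °C → rt
Reagents that add atoms: water, O; sodium chlorite, [Na+].[O-]Cl=O
Why: Acid hydrolysis of the electron-rich enol ether gives the homologated aldehyde, which is oxidised without isolation by the Pinnick protocol; excess 2-methylbut-2-ene removes HOCl before it can chlorinate ring D or the arene.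

Step 5
Reactants: 7 2-[5-(allyloxy)-2,2-dimethyl-2H-chromen-6-yl]acetic acid; 8 (R)-4-benzyloxazolidin-2-one
Product: 10 (4R)-3-{2-[5-(allyloxy)-2,2-dimethyl-2H-chromen-6-yl]acetyl}-4-benzyloxazolidin-2-one, via mixed pivalic anhydride 9 (not isolated)
Conditions: PivCl, Et3N, THF, −20 °C; then 8, LiCl, −20 °C → rt
Reagents that add atoms: none
Why: One-pot N-acylation of the oxazolidinone through the mixed anhydride with LiCl/Et3N activation; no epimerisable centre exists yet.

Step 6
Reactants: 10 (4R)-3-{2-[5-(allyloxy)-2,2-dimethyl-2H-chromen-6-yl]acetyl}-4-benzyloxazolidin-2-one; 11 tert-butyl acrylate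
Product: 12 tert-butyl (4R)-4-[5-(allyloxy)-2,2-dimethyl-2H-chromen-6-yl]-5-[(4R)-4-benzyl-2-oxooxazolidin-3-yl]-5-oxopentanoate
Conditions: TiCl4/Ti(OiPr)4 (3:1, gives TiCl3(OiPr)), iPr2NEt, CH2Cl2, −78 → 0 °C; then 11, 0 °C
Reagents that add atoms: none
Why: Auxiliary-controlled Michael addition of a chelated (Z)-chlorotitanium imide enolate to an acrylate; the acceptor approaches the enolate face opposite the benzyl group of the (R)-auxiliary, the same facial sense as in oxazolidinone alkylations, which gives the (R)-configured α-aryl centre that becomes C3. The tert-butyl ester should stop the reaction at the mono-adduct and survives step 7.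

Step 7
Reactants: 12 tert-butyl (4R)-4-[5-(allyloxy)-2,2-dimethyl-2H-chromen-6-yl]-5-[(4R)-4-benzyl-2-oxooxazolidin-3-yl]-5-oxopentanoate
Product: 13 tert-butyl (4R)-4-[5-(allyloxy)-2,2-dimethyl-2H-chromen-6-yl]-5-hydroxypentanoate
Conditions: LiBH4, H2O (1 equiv), Et2O, 0 °C
Reagents that add atoms: none
Why: LiBH4 reduces the activated exocyclic imide carbonyl chemoselectively and leaves the tert-butyl ester; the cold, weakly basic conditions should not epimerise the α-aryl centre, and the auxiliary is recovered.

Step 8
Reactants: 13 tert-butyl (4R)-4-[5-(allyloxy)-2,2-dimethyl-2H-chromen-6-yl]-5-hydroxypentanoate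
Product: 14 (5R)-5-[5-(allyloxy)-2,2-dimethyl-2H-chromen-6-yl]tetrahydro-2H-pyran-2-one
Conditions: TsOH·H2O (10 mol%), toluene, 80 °C
Reagents that add atoms: none
Why: Acid-catalysed intramolecular transesterification of a δ-hydroxy tert-butyl ester to the six-membered lactone; catalytic sulfonic acid in hot toluene is the medium in which 2,2-dimethylchromenes are themselves made by dehydration, so ring D should survive, and the stereocentre is no longer α to a carbonyl.

Step 9
Reactants: 15 5-bromo-2-methylpent-2-ene; 16 acrolein
Product: 18 7-methylocta-1,6-dien-3-ol (racemic), via Grignard reagent 17 (not isolated)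
Conditions: Mg, THF, rt; then 16, −78 °C; aq. NH4Cl
Reagents that add atoms: none
Why: Grignard formation and 1,2-addition to the enal at low temperature; this places the future prenyl chain and the vinyl group unambiguously on either side of the carbinol carbon.

Step 10
Reactants: 18 7-methylocta-1,6-dien-3-ol
Product: 19 7-methylocta-1,6-dien-3-one
Conditions: Dess–Martin periodinane, NaHCO3, CH2Cl2, 0 °C
Reagents that add atoms: none
Why: Buffered Dess–Martin oxidation of a secondary allylic alcohol gives the polymerisation-prone vinyl ketone without touching the trisubstituted alkene; the enone is used at once.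

Step 11
Reactants: 14 (5R)-5-[5-(allyloxy)-2,2-dimethyl-2H-chromen-6-yl]tetrahydro-2H-pyran-2-one; 19 7-methylocta-1,6-dien-3-one
Product: 21 4-{(2R)-2-[5-(allyloxy)-2,2-dimethyl-2H-chromen-6-yl]-3-hydroxypropyl}-2-(3-methylbut-2-enyl)cyclohexane-1,3-dione, via keto lactone 20 (not isolated)
Conditions: LiN(iPr)2 (1.1 equiv), THF, −78 °C; 19 (1.3 equiv, slow), −78 → −20 °C; then KOtBu (2.2 equiv), tBuOH (1 equiv), −20 °C → rt; 1 M HCl to pH 4
Reagents that add atoms: none
Why: Deprotonation of 14 gives the lactone enolate, whose α-carbon (C4a) adds to the unsubstituted terminus of 19 (C4a–C5) to give 20 as its C6 ketone enolate; any carbonyl adduct returns by retro-aldol on warming. KOtBu/tBuOH then lets the enolates interconvert, and the C8 enolate acylates the lactone carbonyl (C8–C8a) and expels the C2 alkoxide. The closest known type is the Michael–Claisen (dimedone-type) annulation of ester enolates with enones, together with the ring-opening Dieckmann step of lactone annulations. Ring A closes as a carbocycle by 6-(enolendo)-exo-trig acylation. The sequence is pulled forward by formation of the stabilised 1,3-dionate, so the reversible steps before it need not each be selective. Regiochemistry follows from ring size: only the C8 enolate reaches C8a through a six-membered transition state (the C6 enolate would give a four-membered ring), which places the prenyl methylene between the two carbonyls. C4a and C8 form without control and are erased in steps 12 to 14, while C3 is not acidic and stays R. The allyl ether, ring D and the prenyl alkene are inert to amide and alkoxide bases, and slow addition of 19 in the cold limits polymerisation and double addition.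

Step 12
Reactants: 21 4-{(2R)-2-[5-(allyloxy)-2,2-dimethyl-2H-chromen-6-yl]-3-hydroxypropyl}-2-(3-methylbut-2-enyl)cyclohexane-1,3-dione
Product: 22 (3R)-3-[5-(allyloxy)-2,2-dimethyl-2H-chromen-6-yl]-8-(3-methylbut-2-enyl)-2,3,4,4a,5,6-hexahydro-7H-chromen-7-one (C4a epimers)
Conditions: PPTS (10 mol%), 4 Å molecular sieves, toluene, 80 °C
Reagents that add atoms: none
Why: The C2 hydroxyl adds to the C8a carbonyl (six-membered hemiketal; C7 is out of reach) and water is lost towards C8 to give the conjugated vinylogous ester, which closes ring C and differentiates the two dione oxygens. The catalyst is no stronger an acid than the dione enol itself, so addition of the enol to the prenyl double bond should not compete.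

Step 13
Reactants: 22 (3R)-3-[5-(allyloxy)-2,2-dimethyl-2H-chromen-6-yl]-8-(3-methylbut-2-enyl)-2,3,4,4a,5,6-hexahydro-7H-chromen-7-one
Product: 23 (3R)-3-[5-(allyloxy)-2,2-dimethyl-2H-chromen-6-yl]-8-(3-methylbut-2-enyl)-6-(phenylselanyl)-2,3,4,4a,5,6-hexahydro-7H-chromen-7-one
Conditions: LiN(iPr)2, THF, −78 °C; PhSeBr (1.05 equiv), −78 °C
Reagents that add atoms: benzeneselenenyl bromide, Br[Se]c1ccccc1
Why: Kinetic deprotonation of a vinylogous ester by a lithium amide takes place at the α' carbon (C6), and the enolate should be selenenylated at −78 °C faster than PhSeBr adds to the isolated alkenes when no excess is used.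

Step 14
Reactants: 23 (3R)-3-[5-(allyloxy)-2,2-dimethyl-2H-chromen-6-yl]-8-(3-methylbut-2-enyl)-6-(phenylselanyl)-2,3,4,4a,5,6-hexahydro-7H-chromen-7-one
Product: 26 (3R)-3-[5-(allyloxy)-2,2-dimethyl-2H-chromen-6-yl]-8-(3-methylbut-2-enyl)chroman-7-ol, via selenoxide 24 (not isolated), via dienone 25 (not isolated)
Conditions: mCPBA (1.0 equiv), CH2Cl2, −78 °C; then iPr2NH, −78 °C → rt
Reagents that add atoms: none
Why: Oxidation of the selenide by one equivalent of peracid at −78 °C is far faster than epoxidation; selenoxide syn-elimination can only take a C5 hydrogen, and the resulting cross-conjugated dienone with hydrogen on C4a is the keto tautomer of the phenol and should aromatise at once under the amine, which also traps PhSeOH.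

Step 15
Reactants: 26 (3R)-3-[5-(allyloxy)-2,2-dimethyl-2H-chromen-6-yl]-8-(3-methylbut-2-enyl)chroman-7-ol
Product: 27 (3R)-3-(5-hydroxy-2,2-dimethyl-2H-chromen-6-yl)-8-(3-methylbut-2-enyl)chroman-7-ol
Conditions: Pd(PPh3)4 (5 mol%), morpholine, THF, rt
Reagents that add atoms: none
Why: Zerovalent palladium ionises only the allyl aryl ether (a prenyl C–C bond cannot ionise) and morpholine captures the π-allyl fragment; the neutral conditions spare the o-prenylphenol, ring D and C3.

## Compound list

1 | 2,4-dihydroxybenzaldehyde | O=Cc1ccc(O)cc1O | starting material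
2 | 3-methylbut-2-enal | CC(C)=CC=O | starting material
3 | 5-hydroxy-2,2-dimethyl-2H-chromene-6-carbaldehyde | O=Cc1ccc2c(c1O)C=CC(C)(C)O2 | intermediate
4 | 5-(allyloxy)-2,2-dimethyl-2H-chromene-6-carbaldehyde | O=Cc1ccc2c(c1OCC=C)C=CC(C)(C)O2 | intermediate
5 | 5-(allyloxy)-6-(2-methoxyethenyl)-2,2-dimethyl-2H-chromene (E/Z mixture) | COC=Cc1ccc2c(c1OCC=C)C=CC(C)(C)O2 | intermediate
6 | 2-[5-(allyloxy)-2,2-dimethyl-2H-chromen-6-yl]acetaldehyde | O=CCc1ccc2c(c1OCC=C)C=CC(C)(C)O2 | intermediate (not isolated)
7 | 2-[5-(allyloxy)-2,2-dimethyl-2H-chromen-6-yl]acetic acid | OC(=O)Cc1ccc2c(c1OCC=C)C=CC(C)(C)O2 | intermediate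
8 | (R)-4-benzyloxazolidin-2-one | O=C1N[C@H](Cc2ccccc2)CO1 | starting material
9 | 2-[5-(allyloxy)-2,2-dimethyl-2H-chromen-6-yl]acetic pivalic anhydride | CC(C)(C)C(=O)OC(=O)Cc1ccc2c(c1OCC=C)C=CC(C)(C)O2 | intermediate (not isolated)
10 | (4R)-3-{2-[5-(allyloxy)-2,2-dimethyl-2H-chromen-6-yl]acetyl}-4-benzyloxazolidin-2-one | O=C(Cc1ccc2c(c1OCC=C)C=CC(C)(C)O2)N1[C@H](Cc2ccccc2)COC1=O | intermediate
11 | tert-butyl acrylate | C=CC(=O)OC(C)(C)C | starting material
12 | tert-butyl (4R)-4-[5-(allyloxy)-2,2-dimethyl-2H-chromen-6-yl]-5-[(4R)-4-benzyl-2-oxooxazolidin-3-yl]-5-oxopentanoate | CC(C)(C)OC(=O)CC[C@H](c1ccc2c(c1OCC=C)C=CC(C)(C)O2)C(=O)N1[C@H](Cc2ccccc2)COC1=O | intermediate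
13 | tert-butyl (4R)-4-[5-(allyloxy)-2,2-dimethyl-2H-chromen-6-yl]-5-hydroxypentanoate | CC(C)(C)OC(=O)CC[C@H](c1ccc2c(c1OCC=C)C=CC(C)(C)O2)CO | intermediate
14 | (5R)-5-[5-(allyloxy)-2,2-dimethyl-2H-chromen-6-yl]tetrahydro-2H-pyran-2-one | O=C1CC[C@H](c2ccc3c(c2OCC=C)C=CC(C)(C)O3)CO1 | intermediate (key-step precursor)
15 | 5-bromo-2-methylpent-2-ene | CC(C)=CCCBr | starting material
16 | acrolein | C=CC=O | starting material
17 | (4-methylpent-3-enyl)magnesium bromide | CC(C)=CCC[Mg]Br | intermediate (not isolated)
18 | 7-methylocta-1,6-dien-3-ol (racemic) | C=CC(O)CCC=C(C)C | intermediate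
19 | 7-methylocta-1,6-dien-3-one | C=CC(=O)CCC=C(C)C | intermediate (key-step precursor)
20 | (5R)-5-[5-(allyloxy)-2,2-dimethyl-2H-chromen-6-yl]-3-(7-methyl-3-oxooct-6-enyl)tetrahydro-2H-pyran-2-one (C3 epimers) | CC(C)=CCCC(=O)CCC1C[C@H](c2ccc3c(c2OCC=C)C=CC(C)(C)O3)COC1=O | intermediate (not isolated)
21 | 4-{(2R)-2-[5-(allyloxy)-2,2-dimethyl-2H-chromen-6-yl]-3-hydroxypropyl}-2-(3-methylbut-2-enyl)cyclohexane-1,3-dione | OC[C@@H](c1ccc2c(c1OCC=C)C=CC(C)(C)O2)CC1CCC(=O)C(CC=C(C)C)C1=O | intermediate (key-step product)
22 | (3R)-3-[5-(allyloxy)-2,2-dimethyl-2H-chromen-6-yl]-8-(3-methylbut-2-enyl)-2,3,4,4a,5,6-hexahydro-7H-chromen-7-one | CC(C)=CCC1=C2OC[C@@H](c3ccc4c(c3OCC=C)C=CC(C)(C)O4)CC2CCC1=O | intermediate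
23 | (3R)-3-[5-(allyloxy)-2,2-dimethyl-2H-chromen-6-yl]-8-(3-methylbut-2-enyl)-6-(phenylselanyl)-2,3,4,4a,5,6-hexahydro-7H-chromen-7-one | CC(C)=CCC1=C2OC[C@@H](c3ccc4c(c3OCC=C)C=CC(C)(C)O4)CC2CC([Se]c5ccccc5)C1=O | intermediate
24 | (3R)-3-[5-(allyloxy)-2,2-dimethyl-2H-chromen-6-yl]-8-(3-methylbut-2-enyl)-6-(phenylseleninyl)-2,3,4,4a,5,6-hexahydro-7H-chromen-7-one | CC(C)=CCC1=C2OC[C@@H](c3ccc4c(c3OCC=C)C=CC(C)(C)O4)CC2CC([Se](=O)c5ccccc5)C1=O | intermediate (not isolated)
25 | (3R)-3-[5-(allyloxy)-2,2-dimethyl-2H-chromen-6-yl]-8-(3-methylbut-2-enyl)-2,3,4,4a-tetrahydro-7H-chromen-7-one | CC(C)=CCC1=C2OC[C@@H](c3ccc4c(c3OCC=C)C=CC(C)(C)O4)CC2C=CC1=O | intermediate (not isolated)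
26 | (3R)-3-[5-(allyloxy)-2,2-dimethyl-2H-chromen-6-yl]-8-(3-methylbut-2-enyl)chroman-7-ol | CC(C)=CCc1c(O)ccc2c1OC[C@@H](c1ccc3c(c1OCC=C)C=CC(C)(C)O3)C2 | intermediate
27 | (3R)-3-(5-hydroxy-2,2-dimethyl-2H-chromen-6-yl)-8-(3-methylbut-2-enyl)chroman-7-ol | CC(C)=CCc1c(O)ccc2c1OC[C@@H](c1ccc3c(c1O)C=CC(C)(C)O3)C2 | target

## Step count and least certain steps

Total: 15 steps. Longest linear sequence: 13 steps (steps 1 to 8 and 11 to 15; steps 9 and 10 make the enone branch).

Step 11 (key step). The likely failures are carbonyl addition or anionic polymerisation of the vinyl ketone outrunning conjugate addition, incomplete transposition of the ketone enolate to C8, and intermolecular Claisen condensation during the alkoxide stage. The fallback separates the two bond formations. It sets out from 14, which is converted with LiN(iPr)2 and Me3SiCl (THF, −78 °C) into the trimethylsilyl ketene acetal {[(3R)-3-[5-(allyloxy)-2,2-dimethyl-2H-chromen-6-yl]-3,4-dihydro-2H-pyran-6-yl]oxy}trimethylsilane F1. A Mukaiyama–Michael addition of F1 to 19 with catalytic Sc(OTf)3 in CH2Cl2 at −78 °C, followed by aqueous work-up, should give 20, now isolated. A separate Dieckmann closure with KOtBu/tBuOH in THF returns to the route at 21.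

Step 6. The acidic α-aryl imide centre may epimerise under the amine/titanium conditions and lower the diastereoselectivity, and the Lewis acid may ionise the allylic ether of ring D. The fallback uses neither auxiliary nor Lewis acid and sets out from 7:
- The dilithium enediolate of 7 (2.1 equiv LiN(iPr)2, THF, −78 °C) is added to 11 to give racemic 2-[5-(allyloxy)-2,2-dimethyl-2H-chromen-6-yl]-5-tert-butoxy-5-oxopentanoic acid F2.
- Classical resolution by crystallisation of its salt with an enantiopure 1-phenylethylamine (enantiomer and solvent found by screening) gives the (2R)-acid F3.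
- Activation with isobutyl chloroformate and N-methylmorpholine (THF, −15 °C) gives the mixed carbonic anhydride F4, and reduction with NaBH4 in aqueous THF at 0 °C returns to the route at 13.

Step 8. Ring D may undergo acid-induced hydration or oligomerisation before the hindered ester has lactonised. The fallback avoids acid and sets out from 13. Cleavage of the tert-butyl ester with KOtBu/H2O (anhydrous hydroxide) in THF at room temperature gives (4R)-4-[5-(allyloxy)-2,2-dimethyl-2H-chromen-6-yl]-5-hydroxypentanoic acid F5. Closure with EDC·HCl and DMAP in CH2Cl2 returns to the route at 14.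

Step 12. Acid-promoted addition of the dione enol across the prenyl double bond (closure of a dimethyldihydropyran) may compete with hemiketalisation and dehydration, and the hemiketal may undergo retro-Claisen opening. The fallback replaces carbonyl condensation by O-alkylation and sets out from 21. An intramolecular Mitsunobu reaction (PPh3, diisopropyl azodicarboxylate, THF, 0 °C → rt) has the acidic dione enol displace the activated C2 hydroxyl through the C8a oxygen in a six-membered closure under neutral conditions. It returns at 22 and makes no compound outside the list (F0).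

Step 13, with step 14. The selenium electrophile may add to the prenyl or ring D double bond, and proton transfer may move the enolate to the γ position (C4a); in step 14 selenium by-products may oxidise the new phenol. The fallback uses an electrophile that does not add to alkenes and sets out from 22. Sulfinylation of the lithium enolate with methyl benzenesulfinate (THF, −78 → 0 °C) gives (3R)-3-[5-(allyloxy)-2,2-dimethyl-2H-chromen-6-yl]-8-(3-methylbut-2-enyl)-6-(phenylsulfinyl)-2,3,4,4a,5,6-hexahydro-7H-chromen-7-one F6. Thermal sulfoxide elimination (toluene, 90 °C, CaCO3) and tautomerisation through 25 return to the route at 26.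

## Further compounds

F1 | step 11 | {[(3R)-3-[5-(allyloxy)-2,2-dimethyl-2H-chromen-6-yl]-3,4-dihydro-2H-pyran-6-yl]oxy}trimethylsilane | C[Si](C)(C)OC1=CC[C@H](c2ccc3c(c2OCC=C)C=CC(C)(C)O3)CO1
F2 | step 6 | racemic 2-[5-(allyloxy)-2,2-dimethyl-2H-chromen-6-yl]-5-tert-butoxy-5-oxopentanoic acid | CC(C)(C)OC(=O)CCC(c1ccc2c(c1OCC=C)C=CC(C)(C)O2)C(O)=O
F3 | step 6 | (2R)-2-[5-(allyloxy)-2,2-dimethyl-2H-chromen-6-yl]-5-tert-butoxy-5-oxopentanoic acid | CC(C)(C)OC(=O)CC[C@H](c1ccc2c(c1OCC=C)C=CC(C)(C)O2)C(O)=O
F4 | step 6 | (2R)-2-[5-(allyloxy)-2,2-dimethyl-2H-chromen-6-yl]-5-tert-butoxy-5-oxopentanoic isobutyl carbonic anhydride | CC(C)(C)OC(=O)CC[C@H](c1ccc2c(c1OCC=C)C=CC(C)(C)O2)C(=O)OC(=O)OCC(C)C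
F5 | step 8 | (4R)-4-[5-(allyloxy)-2,2-dimethyl-2H-chromen-6-yl]-5-hydroxypentanoic acid | OC(=O)CC[C@H](c1ccc2c(c1OCC=C)C=CC(C)(C)O2)CO
F0 | step 12 | none | none
F6 | step 13 | (3R)-3-[5-(allyloxy)-2,2-dimethyl-2H-chromen-6-yl]-8-(3-methylbut-2-enyl)-6-(phenylsulfinyl)-2,3,4,4a,5,6-hexahydro-7H-chromen-7-one | CC(C)=CCC1=C2OC[C@@H](c3ccc4c(c3OCC=C)C=CC(C)(C)O4)CC2CC(S(=O)c5ccccc5)C1=O
A1 | alternative 1 | 6-[(3R)-7-(methoxymethoxy)-8-(3-methylbut-2-enyl)chroman-3-yl]-2-(3-methylbut-2-enyl)-3-(triisopropylsilyloxy)phenol | CC(C)=CCc1c(OCOC)ccc2c1OC[C@@H](c1ccc(O[Si](C(C)C)(C(C)C)C(C)C)c(CC=C(C)C)c1O)C2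
A2 | alternative 1 | (3E)-1-diazo-4-[(3R)-7-(methoxymethoxy)-8-(3-methylbut-2-enyl)chroman-3-yl]but-3-en-2-one | CC(C)=CCc1c(OCOC)ccc2c1OC[C@@H](/C=C/C(=O)C=[N+]=[N-])C2
A3 | alternative 1 | triisopropyl[(5-methylhex-4-en-1-yn-1-yl)oxy]silane | CC(C)=CCC#CO[Si](C(C)C)(C(C)C)C(C)C
A4 | alternative 1 | (3E)-4-[(3R)-7-(methoxymethoxy)-8-(3-methylbut-2-enyl)chroman-3-yl]buta-1,3-dien-1-one | CC(C)=CCc1c(OCOC)ccc2c1OC[C@@H](/C=C/C=C=O)C2
A5 | alternative 2 | 2-{(1R)-2-[2,4-bis(tert-butyldimethylsilyloxy)-3-(3-methylbut-2-enyl)phenyl]-1-[5-(methoxymethoxy)-2,2-dimethyl-2H-chromen-6-yl]ethyl}-4,4,5,5-tetramethyl-1,3,2-dioxaborolane | CC1(C)OB(OC1(C)C)[C@@H](c1ccc2c(c1OCOC)C=CC(C)(C)O2)Cc1ccc(O[Si](C)(C)C(C)(C)C)c(CC=C(C)C)c1O[Si](C)(C)C(C)(C)C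
A6 | alternative 2 | 1-bromo-2,4-bis(tert-butyldimethylsilyloxy)-3-(3-methylbut-2-enyl)benzene | Brc1ccc(O[Si](C)(C)C(C)(C)C)c(CC=C(C)C)c1O[Si](C)(C)C(C)(C)C
A7 | alternative 2 | 6-bromo-5-(methoxymethoxy)-2,2-dimethyl-2H-chromene | COCOc1c(Br)ccc2OC(C)(C)C=Cc12
A8 | alternative 2 | 2-ethenyl-4,4,5,5-tetramethyl-1,3,2-dioxaborolane | C=CB1OC(C)(C)C(C)(C)O1
A9 | alternative 2 | lithium ethenyl[5-(methoxymethoxy)-2,2-dimethyl-2H-chromen-6-yl](pinacolato)borate | [Li+].C=C[B-]1(c2ccc3OC(C)(C)C=Cc3c2OCOC)OC(C)(C)C(C)(C)O1
A10 | alternative 3 | 6-{(2R)-3-(tert-butyldimethylsilyloxy)-2-[5-(methoxymethoxy)-2,2-dimethyl-2H-chromen-6-yl]propyl}-2-(3-methylbut-2-enyl)-3-(triisopropylsilyloxy)phenol | CC(C)(C)[Si](C)(C)OC[C@@H](c1ccc2c(c1OCOC)C=CC(C)(C)O2)Cc1ccc(O[Si](C(C)C)(C(C)C)C(C)C)c(CC=C(C)C)c1O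
A11 | alternative 3 | (3E,6R)-7-(tert-butyldimethylsilyloxy)-1-diazo-6-[5-(methoxymethoxy)-2,2-dimethyl-2H-chromen-6-yl]hept-3-en-2-one | CC(C)(C)[Si](C)(C)OC[C@@H](c1ccc2c(c1OCOC)C=CC(C)(C)O2)C/C=C/C(=O)C=[N+]=[N-]
A12 | alternative 3 | (3E,6R)-7-(tert-butyldimethylsilyloxy)-6-[5-(methoxymethoxy)-2,2-dimethyl-2H-chromen-6-yl]hepta-1,3-dien-1-one | CC(C)(C)[Si](C)(C)OC[C@@H](c1ccc2c(c1OCOC)C=CC(C)(C)O2)C/C=C/C=C=O
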